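The route rests on cutting the O1–C8a bond of the pyranone (ring C). Ring A has C5–OH and C8–OMe para to each other, the 1,4-dioxygenation of a hydroquinone, with O1 on C8a next to C8. Ring A can therefore be raised to a 2-acyl-1,4-benzoquinone whose only CH carbon is the future C8a. In one operation the enol oxygen of a quinonyl 1,3-diketone adds to that carbon, closing ring C and, after tautomerisation, giving the 5,8-dihydroxyflavone with no leaving group on the arene. The precursor is 5,6-dimethoxy-1,4-benzoquinone carrying a 3-oxo-3-(3,4,5-trimethoxyphenyl)propanoyl group at C2, made by mild iodine(III) oxidation of a p-methoxyphenol diketone. Methylation of C8–OH completes gardenin A.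

Key step: step 4

Remark: gardenin A has no stereocentre, so no stereocontrol is needed; the supplied structures map consistently (quinone CH → C8a, carbonyl beside the acyl group → C5–OH, the other carbonyl → C8–OH), and flavone numbering is used throughout.

Step 1
Reactants: 1 1,2,3,4-tetramethoxybenzene
Product: 3 1-(2-hydroxy-3,4,5-trimethoxyphenyl)ethanone, via 2,3,4,5-tetramethoxyacetophenone 2 (not isolated)
Conditions: AcCl (1.2 equiv), AlCl3 (2.5 equiv), CH2Cl2, 0 °C → rt; aq. HCl
Reagents that add atoms: acetyl chloride, CC(Cl)=O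
Why: Friedel–Crafts acetylation at either of the two symmetry-equivalent free positions gives 2, and excess AlCl3 chelated between the new ketone and the ortho methoxy oxygen should cleave that one methyl ether (chelation-controlled ortho-demethylation), leaving a phenol para to the C5 methoxy group.

Step 2
Reactants: 3 1-(2-hydroxy-3,4,5-trimethoxyphenyl)ethanone, 4 methyl 3,4,5-trimethoxybenzoate
Product: 5 1-(2-hydroxy-3,4,5-trimethoxyphenyl)-3-(3,4,5-trimethoxyphenyl)propane-1,3-dione
Conditions: LiHMDS (4 equiv), THF, −78 °C → rt; cold 1 M HCl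
Reagents that add atoms: none
Why: Crossed Claisen condensation, in which the dilithium phenoxide–enolate of 3 is acylated on carbon by the non-enolisable ester 4 and deprotonation of the product diketone by the excess base drives the equilibrium; the cold, brief acid quench avoids cyclodehydration through the phenol.

Step 3
Reactants: 5 1-(2-hydroxy-3,4,5-trimethoxyphenyl)-3-(3,4,5-trimethoxyphenyl)propane-1,3-dione
Product: 6 2-[3-oxo-3-(3,4,5-trimethoxyphenyl)propanoyl]-5,6-dimethoxy-1,4-benzoquinone
Conditions: PhI(OAc)2 (1.05 equiv), MeCN–H2O (4:1), 0 °C, 10 min; cold CH2Cl2 extraction, crude used at once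
Reagents that add atoms: water, O
Why: Known iodine(III) oxidative demethylation of a p-methoxyphenol, in which the phenol exchanges onto iodine, water attacks the methoxy-bearing para carbon and methanol is lost to give the p-quinone; this should outrun any reaction of the reagent with the hydrogen-bonded diketone enol or the acyl-deactivated trimethoxyphenyl ring.

Step 4
Reactants: 6 2-[3-oxo-3-(3,4,5-trimethoxyphenyl)propanoyl]-5,6-dimethoxy-1,4-benzoquinone
Product: 8 5,8-dihydroxy-6,7-dimethoxy-2-(3,4,5-trimethoxyphenyl)chromen-4-one, via flavone-5,8-quinone 7 (not isolated)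
Conditions: (PhO)2P(O)OH (10 mol%), CH2Cl2 (0.01 M), rt, Ar; then PhI(OAc)2 (1.1 equiv); then aq. Na2S2O4
Reagents that add atoms: none
Why: Proposed new method: the phosphoric acid shuttles the diketone between its tautomers and, by bridging the quinone C1 carbonyl and the neighbouring side-chain carbonyl, should hold the chain so that the distal (aryl-bearing) enol/carbonyl oxygen sits above the one unsubstituted quinone carbon, which is β to both of those carbonyls; that oxygen adds there (oxa-Michael addition, equally an oxa-6π closure of the O=C–C=C–C=C array), making O1–C8a, and loss of the C8a proton aromatises ring A to the 5,8-hydroquinone 8. The closest known reaction types are the Brønsted-acid-accelerated conjugate additions of amines, thiols and electron-rich arenes to C3 of 2-acyl-1,4-benzoquinones and the oxa-6π electrocyclisation of cis-dienones to 2H-pyrans; closure of a diketone enol oxygen onto a quinone to build a flavone has not been demonstrated. Ring C, the only ring formed, closes 6-endo-trig, and no stereocentre is created. The step needs O- rather than C-attack and attack at the CH carbon rather than at a methoxy-bearing one: the diketone carbon could reach that CH only through a four-membered ring, the methoxy-bearing carbons are deactivated vinylogous esters beyond the reach of the tether, and 0.01 M dilution disfavours bimolecular Michael addition of the diketone carbon. Because 8 is expected to pass its two electrons to unreacted 6 (quinone–hydroquinone exchange), PhI(OAc)2 is then added so that all material, including any 6 reduced in this way and thereby re-oxidised to cyclise in turn, ends as flavonequinone 7, and dithionite returns 7 to 8.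

Step 5
Reactants: 8 5,8-dihydroxy-6,7-dimethoxy-2-(3,4,5-trimethoxyphenyl)chromen-4-one
Product: 9 gardenin A, 5-hydroxy-6,7,8-trimethoxy-2-(3,4,5-trimethoxyphenyl)chromen-4-one
Conditions: Me2SO4 (1.1 equiv), K2CO3 (1.5 equiv), degassed acetone, reflux, Ar
Reagents that add atoms: dimethyl sulfate, COS(=O)(=O)OC
Why: Williamson-type O-methylation (classical partial methylation of a 5-hydroxyflavone), in which the C8 phenoxide is alkylated while C5–OH, locked in a hydrogen bond to the C4 carbonyl, is far less nucleophilic and should stay free with one equivalent of electrophile; exclusion of air protects the hydroquinone under base.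

Compound list
1 | 1,2,3,4-tetramethoxybenzene | COc1ccc(OC)c(OC)c1OC | starting material
2 | 1-(2,3,4,5-tetramethoxyphenyl)ethanone | CC(=O)c1cc(OC)c(OC)c(OC)c1OC | intermediate
3 | 1-(2-hydroxy-3,4,5-trimethoxyphenyl)ethanone | CC(=O)c1cc(OC)c(OC)c(OC)c1O | intermediate
4 | methyl 3,4,5-trimethoxybenzoate | COC(=O)c1cc(OC)c(OC)c(OC)c1 | starting material
5 | 1-(2-hydroxy-3,4,5-trimethoxyphenyl)-3-(3,4,5-trimethoxyphenyl)propane-1,3-dione | COc1cc(C(=O)CC(=O)c2cc(OC)c(OC)c(OC)c2O)cc(OC)c1OC | intermediate
6 | 2-[3-oxo-3-(3,4,5-trimethoxyphenyl)propanoyl]-5,6-dimethoxy-1,4-benzoquinone | COC1=C(OC)C(=O)C(C(=O)CC(=O)c2cc(OC)c(OC)c(OC)c2)=CC1=O | intermediate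
7 | 6,7-dimethoxy-2-(3,4,5-trimethoxyphenyl)chromene-4,5,8-trione (flavone-5,8-quinone) | COC1=C(OC)C(=O)C2=C(C1=O)C(=O)C=C(c3cc(OC)c(OC)c(OC)c3)O2 | intermediate
8 | 5,8-dihydroxy-6,7-dimethoxy-2-(3,4,5-trimethoxyphenyl)chromen-4-one | COc1cc(-c2cc(=O)c3c(O)c(OC)c(OC)c(O)c3o2)cc(OC)c1OC | intermediate
9 | gardenin A, 5-hydroxy-6,7,8-trimethoxy-2-(3,4,5-trimethoxyphenyl)chromen-4-one | COc1cc(-c2cc(=O)c3c(O)c(OC)c(OC)c(OC)c3o2)cc(OC)c1OC | target

Total step count: 5. Longest linear sequence: 5 steps (1 → 3 → 5 → 6 → 8 → 9); ester 4 is purchased and enters at step 2.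

Steps most likely to fail

1. Step 4 (proposed new method). The oxygen may add too slowly because the diketone rests as its internally hydrogen-bonded enol. The quinone may then be consumed by bimolecular Michael addition of a diketone carbon, or conversion may stall through quinone–hydroquinone exchange. Fallback with known chemistry, setting out from 4 and returning at 8: purchased 1-(6-hydroxy-2,3,4-trimethoxyphenyl)ethanone F1 is condensed with 4 (LiHMDS, THF) to 1-(6-hydroxy-2,3,4-trimethoxyphenyl)-3-(3,4,5-trimethoxyphenyl)propane-1,3-dione F2. Classical cyclodehydration through the phenol oxygen (H2SO4, AcOH, heat) should give 5,6,7-trimethoxy-2-(3,4,5-trimethoxyphenyl)chromen-4-one F3. BCl3 (CH2Cl2, 0 °C) should cleave only the chelating 5-methyl ether to 5-hydroxy-6,7-dimethoxy-2-(3,4,5-trimethoxyphenyl)chromen-4-one F4. Elbs persulfate oxidation (K2S2O8, aq. KOH, pyridine) then places a sulfate para to the 5-phenoxide at C8, giving potassium 5-hydroxy-6,7-dimethoxy-4-oxo-2-(3,4,5-trimethoxyphenyl)chromen-8-yl sulfate F5. Hot dilute HCl hydrolyses F5 to 8, and step 5 follows unchanged.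

2. Step 3. Water may add to the very electrophilic acylquinone, or the quinone may begin to react before it is extracted. Oxidation may also stray to the ortho methoxy carbon (o-quinone formation) or to the diketone enol. Fallback, setting out from 5 and returning at 6: oxidation in anhydrous methanol (PhI(OAc)2, MeOH, 0 °C) should stop at the p-quinone monoketal 1-(3,3,4,5-tetramethoxy-6-oxocyclohexa-1,4-dien-1-yl)-3-(3,4,5-trimethoxyphenyl)propane-1,3-dione F6, a less electrophilic compound that can be purified. Brief two-phase hydrolysis (aq. CF3CO2H, CH2Cl2, 0 °C) then releases 6 directly into the solvent of step 4.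

3. Step 5. Selectivity between the two hydroxyls may be lost (methylation also at C5–OH), or the hydroquinone may be oxidised by air under base. Fallback, setting out from 8 and returning at 9: exhaustive methylation (excess MeI, K2CO3, DMF, 50 °C) gives 5,6,7,8-tetramethoxy-2-(3,4,5-trimethoxyphenyl)chromen-4-one F7. Chelation-directed cleavage of the 5-methyl ether alone (BCl3, CH2Cl2, 0 °C) then gives 9.

Further compounds
F1 | step 4 | 1-(6-hydroxy-2,3,4-trimethoxyphenyl)ethanone (purchased) | CC(=O)c1c(O)cc(OC)c(OC)c1OC
F2 | step 4 | 1-(6-hydroxy-2,3,4-trimethoxyphenyl)-3-(3,4,5-trimethoxyphenyl)propane-1,3-dione | COc1cc(C(=O)CC(=O)c2c(O)cc(OC)c(OC)c2OC)cc(OC)c1OC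
F3 | step 4 | 5,6,7-trimethoxy-2-(3,4,5-trimethoxyphenyl)chromen-4-one | COc1cc(-c2cc(=O)c3c(OC)c(OC)c(OC)cc3o2)cc(OC)c1OC
F4 | step 4 | 5-hydroxy-6,7-dimethoxy-2-(3,4,5-trimethoxyphenyl)chromen-4-one | COc1cc(-c2cc(=O)c3c(O)c(OC)c(OC)cc3o2)cc(OC)c1OC
F5 | step 4 | potassium 5-hydroxy-6,7-dimethoxy-4-oxo-2-(3,4,5-trimethoxyphenyl)chromen-8-yl sulfate | COc1cc(-c2cc(=O)c3c(O)c(OC)c(OC)c(OS(=O)(=O)[O-])c3o2)cc(OC)c1OC.[K+]
F6 | step 3 | 1-(3,3,4,5-tetramethoxy-6-oxocyclohexa-1,4-dien-1-yl)-3-(3,4,5-trimethoxyphenyl)propane-1,3-dione | COC1=C(OC)C(OC)(OC)C=C(C(=O)CC(=O)c2cc(OC)c(OC)c(OC)c2)C1=O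
F7 | step 5 | 5,6,7,8-tetramethoxy-2-(3,4,5-trimethoxyphenyl)chromen-4-one | COc1cc(-c2cc(=O)c3c(OC)c(OC)c(OC)c(OC)c3o2)cc(OC)c1OC
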